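## The problem

Compound 27 is a 2,3-trans-2,3-diaryl-2,3-dihydro-1-benzofuran. The benzo ring (ring A) carries a hydroxyl at C4 and a 2-(4-hydroxyphenyl)ethyl chain (ring D) at C6; C2 bears a 2,4-dihydroxyphenyl group (ring B) and C3 a 3,5-dihydroxyphenyl group (ring C). A synthesis has to join four oxygenated arenes around two adjacent benzylic stereocentres, (2S,3S), and close the five-membered ether ring between them.

The two centres are not equally robust. C2 is a benzylic aryl ether carbon on an ortho/para-dioxygenated ring, so the C2–O1 bond opens under Brønsted or Lewis acid and, once ring B is a free phenol, also under base. C3 is an ordinary triaryl-substituted methine. C3 therefore holds the absolute configuration, and C2 settles trans to it whenever the ether bond opens and closes again; C3 can control C2, but not the reverse.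

Six free phenols and the labile C2–O1 bond rule out a final BBr3 demethylation or a long hydrogenolysis, so the protecting groups must leave with carbonate/methanol and fluoride. The same donor power of ring B makes any leaving group on its benzylic carbon prone to ionise, which has to be tamed in the fragment that delivers C2.

The enabling feature is that C3a lies between two equivalent oxygens, O1 and the C4 hydroxyl. Ring A is a 2-substituted 5-alkylresorcinol, and C3–C3a–C7a–O1 is an o-quinone methide that lacks only the single carbon C2 with ring B. Whichever of the two oxygens closes the ring, the same compound results.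

## Retrosynthesis

**Protecting groups (27 from 26 from 25).** The last cuts are three O–Si bonds and two O–acyl bonds. Ring B is carried as a bis-pivalate because electron-withdrawing esters keep its benzylic position from ionising. Rings C and D are carried as triisopropylsilyl ethers because they survive butyllithium, dilute methanolic acid and carbonate and leave with buffered fluoride. The C4 hydroxyl stays free throughout. Methyl ethers (Lewis-acid cleavage) and benzyl ethers (hydrogenolysis next to a benzylic C–O bond) were rejected as threats to C2–O1.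

**The [4+1] cut (25 from 13 and 21).** Both bonds to C2 are cut together, C2–C3 and O1–C2.
- Against its neighbours: cutting only O1–C2 would leave the stereodiad to be built in open-chain form. Cutting C3–C3a would mean arylating a resorcinol with uncertain regiochemistry. Cutting C3–ring C on a benzofuran would need a cis-selective reduction and a later epimerisation.
- Simplification: both stereocentres and the heterocycle disappear at once. What remains is racemic sulfone 13, whose stereocentre is erased in quinone methide 22, and sulfonium salt 21, whose only chirality is a purchased C2-symmetric diol.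
- Demands on the forward step: ylide 23 must attack the methide carbon of 22 through carbon, on one face, and betaine 24 must close trans.
- The sulfide is used in stoichiometric amount and recovered. A catalytic cycle with free bromide 20 is excluded because 20 would alkylate the phenoxides.
- Choice of sulfide enantiomer: benzylides of the appropriate enantiomer of the trans-thiolane are known to give (S,S)-diaryloxiranes with aldehydes. The conformer and face model is borrowed from that epoxidation. For 25, the spatial course proposed for the annulation in step 13 translates into the (2S,5S)-sulfide 17 for (S)-C2. Both enantiomers of the diol are commercial, so the antipode of 14 is at hand should the analogy fail.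

**Sulfone 13 from carbinol 11, and 11 from 8 and 9.** The C–S bond is cut first, then C3–C3a. The bond to ring A is made by lithiation between the two MOM ethers of 8 (aryllithium 10) and addition to aldehyde 9. This fixes the position between the oxygens, which electrophilic substitution of a 5-alkylresorcinol would not do cleanly. Acid then removes the MOM groups and turns the carbinol into methyl ether 12, and sulfinate replaces the benzylic oxygen. The forward steps must keep the silyl ethers and must not let the very stabilised benzylic cation attack another resorcinol ring.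

**Ring A–ring D fragment (8 from 7 from 5 from 2 and 3; 2 and 9 from 1).** The two-carbon bridge is cut at the stage of a stilbene. Wittig reaction of aldehyde 2 with ylide 4 from salt 3, then hydrogenation through 6, gives phenol 7 and frees ring D for silylation to 8. One purchased aldehyde, 1, supplies both ring A (as 2) and ring C (as 9). A cross-coupling of two benzylic partners was not preferred because homocoupling would compete.

**Sulfonium salt 21 from 20 and 17.** The S–C bond is cut to benzyl bromide 20 and thiolane 17. Bromide 20 comes from 4-methylresorcinol 18 by acylation (19) and benzylic bromination; this avoids a 2-acyloxybenzyl alcohol, in which the acyl group would migrate. Thiolane 17 comes from diol 14 through dimesylate 15 and thiolate 16 by two inversions. Because 17 is C2-symmetric, alkylation at either lone pair gives the same salt.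

## Roads not taken

**Alternative 1:** The cut goes through ring A itself (C3a–C4 and C7–C7a). The benzo ring is made last by thermal benzannulation of cyclobutenone A2 with siloxyalkyne A3, which already carries C3, C2 and both stereocentres. Electrocyclic opening of A2, [2+2] addition to A3, a second ring opening and six-electron closure would give the resorcinol monosilyl ether A1.
- Merits: the reaction type is established. Ring A arrives with unambiguous substitution and with its two oxygens differentiated (free phenol for O1, silyl ether for the C4 oxygen). No electrophilic quinone methide appears. In these respects it is better than the chosen plan, whose quinone methide 22 has to live with a free, acidic hydroxyl.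
- Weak points: the step builds neither stereocentre nor the heterocycle. A3 must first be made as one stereoisomer of an open-chain, propargylic and doubly benzylic ynol silyl ether and must survive heating. The O1–C2 bond must still be closed from A1 with net retention at C2, which means ionisation at C2 and reliance on the trans preference. The methyl ethers would need Lewis-acid cleavage next to the labile C2–O1 bond.
- Comparison: the chosen plan sets convergence against this reliability. Compounds 13 and 21 come from purchased arenes in short sequences, and one step creates both stereocentres and the ring.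

**Alternative 2:** The cut is C3–C3a. Ring A reaches C3 by a 1,2-aryl shift when flavanone A5 is oxidised with a hypervalent iodine reagent in acidic methanol in the presence of an orthoformate. The pyranone contracts to the dihydrofuran, and the former carbonyl carbon leaves the ring as the ester group of A4.
- Merits: oxidative ring contraction of flavanones to trans-2-aryl-2,3-dihydrobenzofuran-3-carboxylates is known chemistry. A5 is easy to assemble. C2 can be set by established asymmetric flavanone chemistry and then directs C3. In precedent for the key step this road is ahead of the chosen one.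
- Weak points: A4 carries an ester on C3 where ring C must stand. The carboxyl carbon must be excised and replaced by an aryl group at a benzylic stereocentre, or be built up atom by atom into ring C, and either continuation is long. The electron-rich rings of A5 face an oxidant and strong acid, where dehydrogenation, nuclear oxidation and retro-oxa-Michael opening (loss of the C2 configuration) compete. The conditions force methyl ethers and hence a Lewis-acid end-game.
- Comparison: the chosen plan has ring C in place before the key step (aldehyde 9) and needs no step after it except deprotection.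

**Alternative 3:** The cut lies inside ring C (C1'–C2'). The ring is folded from diketo-dioxinone A7, whose chain hangs on C3. Mild base brings about an intramolecular aldol reaction between the dioxinone carbon and the ketone next to C3, and dehydration and enolisation give the protected resorcylate A6.
- Merits: the hindered C3–aryl bond is never made by coupling. The 3,5-dioxygenation of ring C follows from the chain. The conditions are mild. Its regiocontrol over ring C is at least as good as in the chosen plan.
- Weak points: A7 has to be grown from a C3 carbonyl compound such as A4 by several chain extensions. In A7, C3 is alpha to a ketone and beta to the aryloxy oxygen O1, so enolisation can open the dihydrofuran by beta-elimination and destroy both stereocentres. After folding, the acetonide must be cleaved, the carboxyl group removed and four methyl ethers cleaved.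
- Comparison: this is the longest road. The chosen plan simply buys ring C as 1 and attaches it in one step (8 and 9 to 11).

Key step: step 13

Assumption: benzylide 23 is taken to meet the quinone methide through the conformer and on the face described in step 13, by analogy with the way such benzylides meet aldehydes; the (2S,5S)-sulfide is assigned to the (2S,3S) product on that basis.

## Steps

Step 1
Reactants: 1 3,5-dihydroxybenzaldehyde
Product: 2 3,5-bis(methoxymethoxy)benzaldehyde
Conditions: MOMCl, i-Pr2NEt, CH2Cl2, 0 °C to rt
Reagents that add atoms: chloromethyl methyl ether, COCCl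
Why: O-alkylation of both phenols to the mixed acetals (MOM protection); the two MOM ethers later direct lithiation to the carbon between them.

Step 2
Reactants: 2 3,5-bis(methoxymethoxy)benzaldehyde; 3 (4-benzyloxybenzyl)triphenylphosphonium chloride
Product: 5 1-[2-(4-benzyloxyphenyl)ethenyl]-3,5-bis(methoxymethoxy)benzene (E/Z mixture), via phosphonium ylide 4 (not isolated)
Conditions: KOtBu, THF, 0 °C to rt
Reagents that add atoms: none
Why: Wittig olefination of a non-enolisable aldehyde with a semi-stabilised benzylide; the E/Z mixture is of no consequence because the double bond is saturated in the next step.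

Step 3
Reactants: 5 1-[2-(4-benzyloxyphenyl)ethenyl]-3,5-bis(methoxymethoxy)benzene
Product: 7 4-{2-[3,5-bis(methoxymethoxy)phenyl]ethyl}phenol, via bibenzyl benzyl ether 6 (not isolated)
Conditions: H2 (1 atm), 10% Pd/C, EtOAc/MeOH, rt
Reagents that add atoms: none
Why: Catalytic hydrogenation saturates the stilbene and hydrogenolysis then cleaves the benzyl ether in the same operation; MOM ethers are inert to H2 over Pd/C.

Step 4
Reactants: 7 4-{2-[3,5-bis(methoxymethoxy)phenyl]ethyl}phenol
Product: 8 {4-[2-(3,5-bis(methoxymethoxy)phenyl)ethyl]phenoxy}triisopropylsilane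
Conditions: TIPSCl, imidazole, DMF, rt
Reagents that add atoms: chlorotriisopropylsilane, CC(C)[Si](Cl)(C(C)C)C(C)C
Why: Imidazole-promoted silylation of the phenol; the bulky TIPS ether tolerates n-BuLi, dilute methanolic HCl and Cs2CO3 and leaves with fluoride at the end.

Step 5
Reactants: 1 3,5-dihydroxybenzaldehyde
Product: 9 3,5-bis(triisopropylsilyloxy)benzaldehyde
Conditions: TIPSCl, imidazole, DMF, rt
Reagents that add atoms: chlorotriisopropylsilane, CC(C)[Si](Cl)(C(C)C)C(C)C
Why: The same phenol silylation on both hydroxyls; the aldehyde is untouched and ring C is now protected in a form that survives aryllithium addition.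

Step 6
Reactants: 8 {4-[2-(3,5-bis(methoxymethoxy)phenyl)ethyl]phenoxy}triisopropylsilane; 9 3,5-bis(triisopropylsilyloxy)benzaldehyde
Product: 11 racemic [2,6-bis(methoxymethoxy)-4-{2-[4-(triisopropylsilyloxy)phenyl]ethyl}phenyl][3,5-bis(triisopropylsilyloxy)phenyl]methanol, via aryllithium 10 (not isolated)
Conditions: n-BuLi, THF, 0 °C; then 9, −78 °C to 0 °C; H2O
Reagents that add atoms: none
Why: Directed ortho-metalation: the two MOM ethers co-operate, so n-BuLi removes the proton on the carbon between them (the future C3a), and 1,2-addition to the aldehyde forms the C3–C3a bond. The carbinol is racemic, which does not matter because C3 becomes trigonal in the quinone methide; a neutral work-up protects the easily ionised benzhydrol.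

Step 7
Reactants: 11 racemic [2,6-bis(methoxymethoxy)-4-{2-[4-(triisopropylsilyloxy)phenyl]ethyl}phenyl][3,5-bis(triisopropylsilyloxy)phenyl]methanol
Product: 13 racemic 2-{[3,5-bis(triisopropylsilyloxy)phenyl](4-methylbenzenesulfonyl)methyl}-5-{2-[4-(triisopropylsilyloxy)phenyl]ethyl}benzene-1,3-diol, via benzylic methyl ether 12 (not isolated)
Conditions: conc. HCl (cat.), MeOH/THF, 40 °C; evaporate; p-TolSO2H, CH2Cl2, rt
Reagents that add atoms: p-toluenesulfinic acid, Cc1ccc(cc1)S(=O)O
Why: Acid-catalysed acetal exchange removes both MOM groups as dimethoxymethane and the ionisable carbinol is solvolysed to its methyl ether; the sulfinic acid then ionises this ether and the sulfinate is S-alkylated by the 2,6-dihydroxybenzhydryl cation (SN1 substitution, the usual route to 2-(1-tosylalkyl)phenols). The free ring A positions are flanked by a hydroxyl and the chain, which slows self-alkylation, and aryl TIPS ethers withstand the dilute acid.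

Step 8
Reactants: 14 (2R,5R)-hexane-2,5-diol
Product: 15 (2R,5R)-hexane-2,5-diyl dimethanesulfonate
Conditions: MsCl, Et3N, CH2Cl2, −20 to 0 °C
Reagents that add atoms: methanesulfonyl chloride, CS(=O)(=O)Cl
Why: Sulfonylation of both secondary alcohols at oxygen; the C–O bonds are not touched, so both centres keep their configuration.

Step 9
Reactants: 15 (2R,5R)-hexane-2,5-diyl dimethanesulfonate
Product: 17 (2S,5S)-2,5-dimethylthiolane, via mesyloxy thiolate 16 (not isolated)
Conditions: Na2S·9H2O, DMSO, rt
Reagents that add atoms: sodium sulfide Na2S, [Na+].[Na+].[S-2]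
Why: Double SN2 displacement by sulfide, first intermolecular and then 5-exo-tet; each substitution inverts, so the (2R,5R)-dimesylate gives the (2S,5S)-thiolane.

Step 10
Reactants: 18 4-methylbenzene-1,3-diol
Product: 19 4-methyl-1,3-phenylene bis(2,2-dimethylpropanoate)
Conditions: PivCl, Et3N, DMAP (cat.), CH2Cl2, 0 °C to rt
Reagents that add atoms: pivaloyl chloride, CC(C)(C)C(=O)Cl
Why: DMAP-catalysed acylation of both phenols; the hindered, electron-withdrawing esters deactivate the ring for the next step and later stabilise the sulfonium salt.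

Step 11
Reactants: 19 4-methyl-1,3-phenylene bis(2,2-dimethylpropanoate)
Product: 20 4-(bromomethyl)-1,3-phenylene bis(2,2-dimethylpropanoate)
Conditions: NBS, AIBN (cat.), PhCF3, 80 °C
Reagents that add atoms: N-bromosuccinimide, O=C1CCC(=O)N1Br
Why: Wohl–Ziegler radical bromination of the benzylic methyl group; the acyloxy groups suppress electrophilic ring bromination and one equivalent of NBS limits a second bromination.

Step 12
Reactants: 20 4-(bromomethyl)-1,3-phenylene bis(2,2-dimethylpropanoate); 17 (2S,5S)-2,5-dimethylthiolane
Product: 21 (2S,5S)-1-[2,4-bis(2,2-dimethylpropanoyloxy)benzyl]-2,5-dimethylthiolan-1-ium tetrafluoroborate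
Conditions: AgBF4, CH2Cl2, 0 °C to rt, dark
Reagents that add atoms: silver tetrafluoroborate AgBF4, [Ag+].F[B-](F)(F)F
Why: S-alkylation of the sulfide by the benzyl bromide, driven by precipitation of AgBr and made irreversible by the non-nucleophilic counter-ion; the two lone pairs of the C2-symmetric sulfide are equivalent, so a single sulfonium salt forms.

Step 13
Reactants: 13 racemic 2-{[3,5-bis(triisopropylsilyloxy)phenyl](4-methylbenzenesulfonyl)methyl}-5-{2-[4-(triisopropylsilyloxy)phenyl]ethyl}benzene-1,3-diol; 21 (2S,5S)-1-[2,4-bis(2,2-dimethylpropanoyloxy)benzyl]-2,5-dimethylthiolan-1-ium tetrafluoroborate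
Product: 25 4-[(2S,3S)-3-[3,5-bis(triisopropylsilyloxy)phenyl]-4-hydroxy-6-{2-[4-(triisopropylsilyloxy)phenyl]ethyl}-2,3-dihydro-1-benzofuran-2-yl]-1,3-phenylene bis(2,2-dimethylpropanoate), via quinone methide cesium salt 22 (not isolated), via sulfonium benzylide 23 (not isolated), via betaine 24 (not isolated)
Conditions: Cs2CO3, MeCN/THF, −20 °C to rt; pH 6 buffer
Reagents that add atoms: none
Why: Proposed new method: Cs2CO3 deprotonates a phenol of 13, the phenoxide expels p-toluenesulfinate by 1,4-elimination to give quinone methide 22 (held as the cesium salt of its remaining hydroxyl), and the same base converts 21 into benzylide 23; conjugate addition of the ylide carbon to the methide carbon forms C2–C3, re-aromatises ring A and gives betaine 24, whose phenoxide displaces the thiolane at C2 to form O1–C2. The closest known reaction type is the [4+1] annulation of quinone methides released from 2-(1-tosylalkyl)phenols with carbonyl-stabilised sulfonium ylides, which gives trans-2,3-dihydrobenzofurans; new here are the semi-stabilised benzylic ylide and stoichiometric control by a C2-symmetric sulfide, a combination so far established for the epoxidation of aldehydes. The dihydrofuran ring closes in the 5-exo-tet mode by intramolecular SN2 substitution with inversion at C2. C2 is controlled by the sulfide: the ylide should react through the conformer with its aryl group turned away from the thiolane ring and on the face remote from the methyl group that is cis to the ylide carbon, which with the (2S,5S)-sulfide gives (R)-C2 in 24 and (S)-C2 in 25 after inversion. C3 is set in the same C–C bond formation by relative topicity, since addition and closure both run with the two aryl groups anti, which leads to the trans isomer, also the more stable one. The step needs enantioselectivity and trans selectivity (secured as described), C- instead of O-alkylation (the hindered 2,6-disubstituted phenoxides are poor SN2 partners for the ortho-substituted benzylsulfonium ion, and the ylide is no alkylating agent) and a sulfonium salt that does not ionise (secured by the two pivalates on ring B). Because the two oxygens ortho to C3a are equivalent, either may become O1 and the other appears as the C4 hydroxyl after the buffered work-up.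

Step 14
Reactants: 25 4-[(2S,3S)-3-[3,5-bis(triisopropylsilyloxy)phenyl]-4-hydroxy-6-{2-[4-(triisopropylsilyloxy)phenyl]ethyl}-2,3-dihydro-1-benzofuran-2-yl]-1,3-phenylene bis(2,2-dimethylpropanoate)
Product: 26 4-[(2S,3S)-3-[3,5-bis(triisopropylsilyloxy)phenyl]-4-hydroxy-6-{2-[4-(triisopropylsilyloxy)phenyl]ethyl}-2,3-dihydro-1-benzofuran-2-yl]benzene-1,3-diol
Conditions: K2CO3, MeOH/THF, 0 °C to rt, Ar
Reagents that add atoms: none
Why: Base-catalysed transesterification (methanolysis) of the two aryl pivalates; aryl esters cleave under conditions that leave aryl TIPS ethers in place, and short, cold treatment under argon limits the time the ring B phenoxide is exposed to base.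

Step 15
Reactants: 26 4-[(2S,3S)-3-[3,5-bis(triisopropylsilyloxy)phenyl]-4-hydroxy-6-{2-[4-(triisopropylsilyloxy)phenyl]ethyl}-2,3-dihydro-1-benzofuran-2-yl]benzene-1,3-diol
Product: 27 4-[(2S,3S)-3-(3,5-dihydroxyphenyl)-4-hydroxy-6-[2-(4-hydroxyphenyl)ethyl]-2,3-dihydro-1-benzofuran-2-yl]benzene-1,3-diol
Conditions: HF·pyridine, pyridine, THF, 0 °C to rt
Reagents that add atoms: none
Why: Fluoride-induced cleavage of the three aryl silyl ethers (Si–F bond formation) in a pyridine-buffered medium; neither strong base nor a Lewis acid is present, so the C2–O1 bond and both stereocentres are left alone.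

## Compound list

1 | 3,5-dihydroxybenzaldehyde | O=Cc1cc(O)cc(O)c1 | starting material
2 | 3,5-bis(methoxymethoxy)benzaldehyde | O=Cc1cc(OCOC)cc(OCOC)c1 | intermediate
3 | (4-benzyloxybenzyl)triphenylphosphonium chloride | [Cl-].c1ccc(cc1)COc1ccc(C[P+](c2ccccc2)(c2ccccc2)c2ccccc2)cc1 | starting material
4 | (4-benzyloxybenzylidene)triphenylphosphorane (formed in the flask, step 2) | c1ccc(cc1)COc1ccc(C=P(c2ccccc2)(c2ccccc2)c2ccccc2)cc1 | intermediate
5 | 1-[2-(4-benzyloxyphenyl)ethenyl]-3,5-bis(methoxymethoxy)benzene (E/Z mixture) | COCOc1cc(C=Cc2ccc(OCc3ccccc3)cc2)cc(OCOC)c1 | intermediate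
6 | 1-[2-(4-benzyloxyphenyl)ethyl]-3,5-bis(methoxymethoxy)benzene (formed in the flask, step 3) | COCOc1cc(CCc2ccc(OCc3ccccc3)cc2)cc(OCOC)c1 | intermediate
7 | 4-{2-[3,5-bis(methoxymethoxy)phenyl]ethyl}phenol | COCOc1cc(CCc2ccc(O)cc2)cc(OCOC)c1 | intermediate
8 | {4-[2-(3,5-bis(methoxymethoxy)phenyl)ethyl]phenoxy}triisopropylsilane | COCOc1cc(CCc2ccc(O[Si](C(C)C)(C(C)C)C(C)C)cc2)cc(OCOC)c1 | intermediate
9 | 3,5-bis(triisopropylsilyloxy)benzaldehyde | O=Cc1cc(O[Si](C(C)C)(C(C)C)C(C)C)cc(O[Si](C(C)C)(C(C)C)C(C)C)c1 | intermediate
10 | 2,6-bis(methoxymethoxy)-4-{2-[4-(triisopropylsilyloxy)phenyl]ethyl}phenyllithium (formed in the flask, step 6) | [Li]c1c(OCOC)cc(CCc2ccc(O[Si](C(C)C)(C(C)C)C(C)C)cc2)cc1OCOC | intermediate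
11 | racemic [2,6-bis(methoxymethoxy)-4-{2-[4-(triisopropylsilyloxy)phenyl]ethyl}phenyl][3,5-bis(triisopropylsilyloxy)phenyl]methanol | OC(c1cc(O[Si](C(C)C)(C(C)C)C(C)C)cc(O[Si](C(C)C)(C(C)C)C(C)C)c1)c1c(OCOC)cc(CCc2ccc(O[Si](C(C)C)(C(C)C)C(C)C)cc2)cc1OCOC | intermediate
12 | racemic 2-{[3,5-bis(triisopropylsilyloxy)phenyl](methoxy)methyl}-5-{2-[4-(triisopropylsilyloxy)phenyl]ethyl}benzene-1,3-diol (formed in the flask, step 7) | COC(c1cc(O[Si](C(C)C)(C(C)C)C(C)C)cc(O[Si](C(C)C)(C(C)C)C(C)C)c1)c1c(O)cc(CCc2ccc(O[Si](C(C)C)(C(C)C)C(C)C)cc2)cc1O | intermediate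
13 | racemic 2-{[3,5-bis(triisopropylsilyloxy)phenyl](4-methylbenzenesulfonyl)methyl}-5-{2-[4-(triisopropylsilyloxy)phenyl]ethyl}benzene-1,3-diol | Cc1ccc(cc1)S(=O)(=O)C(c1cc(O[Si](C(C)C)(C(C)C)C(C)C)cc(O[Si](C(C)C)(C(C)C)C(C)C)c1)c1c(O)cc(CCc2ccc(O[Si](C(C)C)(C(C)C)C(C)C)cc2)cc1O | intermediate
14 | (2R,5R)-hexane-2,5-diol | C[C@@H](O)CC[C@@H](C)O | starting material
15 | (2R,5R)-hexane-2,5-diyl dimethanesulfonate | C[C@@H](OS(C)(=O)=O)CC[C@@H](C)OS(C)(=O)=O | intermediate
16 | sodium (2S,5R)-5-(methanesulfonyloxy)hexane-2-thiolate (formed in the flask, step 9) | C[C@H]([S-])CC[C@@H](C)OS(C)(=O)=O.[Na+] | intermediate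
17 | (2S,5S)-2,5-dimethylthiolane | C[C@H]1CC[C@H](C)S1 | intermediate
18 | 4-methylbenzene-1,3-diol | Cc1ccc(O)cc1O | starting material
19 | 4-methyl-1,3-phenylene bis(2,2-dimethylpropanoate) | Cc1ccc(OC(=O)C(C)(C)C)cc1OC(=O)C(C)(C)C | intermediate
20 | 4-(bromomethyl)-1,3-phenylene bis(2,2-dimethylpropanoate) | BrCc1ccc(OC(=O)C(C)(C)C)cc1OC(=O)C(C)(C)C | intermediate
21 | (2S,5S)-1-[2,4-bis(2,2-dimethylpropanoyloxy)benzyl]-2,5-dimethylthiolan-1-ium tetrafluoroborate | C[C@H]1CC[C@H](C)[S+]1Cc1ccc(OC(=O)C(C)(C)C)cc1OC(=O)C(C)(C)C.F[B-](F)(F)F | intermediate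
22 | cesium 6-[3,5-bis(triisopropylsilyloxy)benzylidene]-5-oxo-3-{2-[4-(triisopropylsilyloxy)phenyl]ethyl}cyclohexa-1,3-dien-1-olate, the ring A quinone methide (formed in the flask, step 13) | O=C1C=C(CCc2ccc(O[Si](C(C)C)(C(C)C)C(C)C)cc2)C=C([O-])C1=Cc1cc(O[Si](C(C)C)(C(C)C)C(C)C)cc(O[Si](C(C)C)(C(C)C)C(C)C)c1.[Cs+] | intermediate
23 | (2S,5S)-1-[2,4-bis(2,2-dimethylpropanoyloxy)benzylidene]-2,5-dimethylthiolane, the sulfonium benzylide (formed in the flask, step 13) | C[C@H]1CC[C@H](C)[S+]1[CH-]c1ccc(OC(=O)C(C)(C)C)cc1OC(=O)C(C)(C)C | intermediate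
24 | betaine: cesium salt of 2-{(1S,2R)-2-[2,4-bis(2,2-dimethylpropanoyloxy)phenyl]-1-[3,5-bis(triisopropylsilyloxy)phenyl]-2-[(2S,5S)-2,5-dimethylthiolan-1-ium-1-yl]ethyl}-5-{2-[4-(triisopropylsilyloxy)phenyl]ethyl}benzene-1,3-diolate (formed in the flask, step 13) | C[C@H]1CC[C@H](C)[S+]1[C@@H](c1ccc(OC(=O)C(C)(C)C)cc1OC(=O)C(C)(C)C)[C@@H](c1cc(O[Si](C(C)C)(C(C)C)C(C)C)cc(O[Si](C(C)C)(C(C)C)C(C)C)c1)c1c([O-])cc(CCc2ccc(O[Si](C(C)C)(C(C)C)C(C)C)cc2)cc1[O-].[Cs+] | intermediate
25 | 4-[(2S,3S)-3-[3,5-bis(triisopropylsilyloxy)phenyl]-4-hydroxy-6-{2-[4-(triisopropylsilyloxy)phenyl]ethyl}-2,3-dihydro-1-benzofuran-2-yl]-1,3-phenylene bis(2,2-dimethylpropanoate) | CC(C)[Si](C(C)C)(C(C)C)Oc1ccc(CCc2cc(O)c3c(c2)O[C@H](c2ccc(OC(=O)C(C)(C)C)cc2OC(=O)C(C)(C)C)[C@H]3c2cc(O[Si](C(C)C)(C(C)C)C(C)C)cc(O[Si](C(C)C)(C(C)C)C(C)C)c2)cc1 | intermediate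
26 | 4-[(2S,3S)-3-[3,5-bis(triisopropylsilyloxy)phenyl]-4-hydroxy-6-{2-[4-(triisopropylsilyloxy)phenyl]ethyl}-2,3-dihydro-1-benzofuran-2-yl]benzene-1,3-diol | CC(C)[Si](C(C)C)(C(C)C)Oc1ccc(CCc2cc(O)c3c(c2)O[C@H](c2ccc(O)cc2O)[C@H]3c2cc(O[Si](C(C)C)(C(C)C)C(C)C)cc(O[Si](C(C)C)(C(C)C)C(C)C)c2)cc1 | intermediate
27 | 4-[(2S,3S)-3-(3,5-dihydroxyphenyl)-4-hydroxy-6-[2-(4-hydroxyphenyl)ethyl]-2,3-dihydro-1-benzofuran-2-yl]benzene-1,3-diol (CNP0329616.1) | Oc1ccc(CCc2cc(O)c3c(c2)O[C@H](c2ccc(O)cc2O)[C@H]3c2cc(O)cc(O)c2)cc1 | target

## Step count and risks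

Total: 15 steps. Longest linear sequence: 9 steps (steps 1, 2, 3, 4, 6, 7, 13, 14, 15).

**Step 13 (key step, proposed new method).**
- What may go wrong, reactivity: the second hydroxyl of ring A is acidic, so the quinone methide is present as its conjugate base and may add the ylide only slowly. That leaves time for decay of the ylide by O-to-C acyl transfer from the ortho pivalate or by ring-opening elimination of the thiolanium, and for O-benzylation of phenoxides by unreacted sulfonium salt.
- What may go wrong, selectivity: poor facial selectivity in the C–C bond formation, or epimerisation of the betaine at C2 through re-formation of an ylide, would erode the enantiomeric purity or give the cis isomer.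
- Fallback (known chemistry, stepwise, no annulation), from carbinol 11: hydrogenolysis of the doubly benzylic hydroxyl (H2, Pd(OH)2/C) gives the diarylmethane 2-[3,5-bis(triisopropylsilyloxy)benzyl]-1,3-bis(methoxymethoxy)-5-{2-[4-(triisopropylsilyloxy)phenyl]ethyl}benzene F1. Deprotonation of F1 at the doubly benzylic carbon with n-BuLi and addition to 2,4-bis(methoxymethoxy)benzaldehyde F2 (from 2,4-dihydroxybenzaldehyde and MOMCl) gives the carbinol 1-[2,4-bis(methoxymethoxy)phenyl]-2-[2,6-bis(methoxymethoxy)-4-{2-[4-(triisopropylsilyloxy)phenyl]ethyl}phenyl]-2-[3,5-bis(triisopropylsilyloxy)phenyl]ethanol F3 as a mixture of diastereomers. Methanolic HCl removes the four MOM groups, and the cation at C2, stabilised by ring B, is captured by a ring A hydroxyl under thermodynamic control. This gives the racemic trans compound, that is 26 together with its (2R,3R) enantiomer F4. Separation on a chiral stationary phase returns the route to 26.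

**Step 7.**
- What may go wrong: acid-induced self-condensation through the benzylic cation during MOM cleavage (C-alkylation of a second resorcinol ring, or capture of the cation by a MOM oxygen to a cyclic acetal), partial loss of silyl groups, and reversal of the sulfone formation on acidic silica.
- Fallback, from 11: take the benzylic carbon out of play at the ketone oxidation level. Dess–Martin oxidation gives the benzophenone [2,6-bis(methoxymethoxy)-4-{2-[4-(triisopropylsilyloxy)phenyl]ethyl}phenyl][3,5-bis(triisopropylsilyloxy)phenyl]methanone F5. Methanolic HCl then removes the MOM groups with no ionisable benzylic group present and gives the 2,6-dihydroxybenzophenone F6. NaBH4 at 0 °C reduces F6 to the triol 2-{[3,5-bis(triisopropylsilyloxy)phenyl](hydroxy)methyl}-5-{2-[4-(triisopropylsilyloxy)phenyl]ethyl}benzene-1,3-diol F7, and p-TolSO2H in CH2Cl2 converts F7 into 13.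

**Step 11.**
- What may go wrong: over-bromination to the benzal bromide or incomplete conversion, giving mixtures that are hard to separate.
- Fallback, from 19: brominate exhaustively with excess NBS to the gem-dibromide 4-(dibromomethyl)-1,3-phenylene bis(2,2-dimethylpropanoate) F8, then remove one bromine selectively with (EtO)2P(O)H and i-Pr2NEt to reach 20.

**Step 14.**
- What may go wrong: base-induced opening of the C2–O1 bond through the ring B phenoxide, followed by epimerisation or isomerisation to an open-chain stilbene; air oxidation of the phenoxides; partial loss of silyl groups.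
- Fallback, from 25 to 26 with no new compound: cleave the pivalates reductively with i-Bu2AlH in CH2Cl2 at −78 °C, so that the phenols are released as aluminium phenoxides in an aprotic medium and never meet methanolic base.

## Further compounds

F1 | step 13 | 2-[3,5-bis(triisopropylsilyloxy)benzyl]-1,3-bis(methoxymethoxy)-5-{2-[4-(triisopropylsilyloxy)phenyl]ethyl}benzene | COCOc1cc(CCc2ccc(O[Si](C(C)C)(C(C)C)C(C)C)cc2)cc(OCOC)c1Cc1cc(O[Si](C(C)C)(C(C)C)C(C)C)cc(O[Si](C(C)C)(C(C)C)C(C)C)c1
F2 | step 13 | 2,4-bis(methoxymethoxy)benzaldehyde | O=Cc1ccc(OCOC)cc1OCOC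
F3 | step 13 | 1-[2,4-bis(methoxymethoxy)phenyl]-2-[2,6-bis(methoxymethoxy)-4-{2-[4-(triisopropylsilyloxy)phenyl]ethyl}phenyl]-2-[3,5-bis(triisopropylsilyloxy)phenyl]ethanol (mixture of diastereomers, racemic) | OC(c1ccc(OCOC)cc1OCOC)C(c1cc(O[Si](C(C)C)(C(C)C)C(C)C)cc(O[Si](C(C)C)(C(C)C)C(C)C)c1)c1c(OCOC)cc(CCc2ccc(O[Si](C(C)C)(C(C)C)C(C)C)cc2)cc1OCOC
F4 | step 13 | 4-[(2R,3R)-3-[3,5-bis(triisopropylsilyloxy)phenyl]-4-hydroxy-6-{2-[4-(triisopropylsilyloxy)phenyl]ethyl}-2,3-dihydro-1-benzofuran-2-yl]benzene-1,3-diol (enantiomer of 26) | CC(C)[Si](C(C)C)(C(C)C)Oc1ccc(CCc2cc(O)c3c(c2)O[C@@H](c2ccc(O)cc2O)[C@@H]3c2cc(O[Si](C(C)C)(C(C)C)C(C)C)cc(O[Si](C(C)C)(C(C)C)C(C)C)c2)cc1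
F5 | step 7 | [2,6-bis(methoxymethoxy)-4-{2-[4-(triisopropylsilyloxy)phenyl]ethyl}phenyl][3,5-bis(triisopropylsilyloxy)phenyl]methanone | O=C(c1cc(O[Si](C(C)C)(C(C)C)C(C)C)cc(O[Si](C(C)C)(C(C)C)C(C)C)c1)c1c(OCOC)cc(CCc2ccc(O[Si](C(C)C)(C(C)C)C(C)C)cc2)cc1OCOC
F6 | step 7 | [2,6-dihydroxy-4-{2-[4-(triisopropylsilyloxy)phenyl]ethyl}phenyl][3,5-bis(triisopropylsilyloxy)phenyl]methanone | O=C(c1cc(O[Si](C(C)C)(C(C)C)C(C)C)cc(O[Si](C(C)C)(C(C)C)C(C)C)c1)c1c(O)cc(CCc2ccc(O[Si](C(C)C)(C(C)C)C(C)C)cc2)cc1O
F7 | step 7 | racemic 2-{[3,5-bis(triisopropylsilyloxy)phenyl](hydroxy)methyl}-5-{2-[4-(triisopropylsilyloxy)phenyl]ethyl}benzene-1,3-diol | OC(c1cc(O[Si](C(C)C)(C(C)C)C(C)C)cc(O[Si](C(C)C)(C(C)C)C(C)C)c1)c1c(O)cc(CCc2ccc(O[Si](C(C)C)(C(C)C)C(C)C)cc2)cc1O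
F8 | step 11 | 4-(dibromomethyl)-1,3-phenylene bis(2,2-dimethylpropanoate) | BrC(Br)c1ccc(OC(=O)C(C)(C)C)cc1OC(=O)C(C)(C)C
F0 | step 14 | none | none
A1 | alternative 1 | 2-[(1S,2S)-2-(tert-butyldimethylsilyloxy)-2-(2,4-dimethoxyphenyl)-1-(3,5-dimethoxyphenyl)ethyl]-5-[2-(4-methoxyphenyl)ethyl]-3-(triisopropylsilyloxy)phenol | COc1ccc(CCc2cc(O)c([C@H](c3cc(OC)cc(OC)c3)[C@H](O[Si](C)(C)C(C)(C)C)c3ccc(OC)cc3OC)c(O[Si](C(C)C)(C(C)C)C(C)C)c2)cc1
A2 | alternative 1 | 3-[2-(4-methoxyphenyl)ethyl]cyclobut-2-en-1-one | O=C1C=C(CCc2ccc(OC)cc2)C1
A3 | alternative 1 | (3S,4S)-4-(tert-butyldimethylsilyloxy)-4-(2,4-dimethoxyphenyl)-3-(3,5-dimethoxyphenyl)-1-(triisopropylsilyloxy)but-1-yne | CC(C)[Si](C(C)C)(C(C)C)OC#C[C@H](c1cc(OC)cc(OC)c1)[C@H](O[Si](C)(C)C(C)(C)C)c1ccc(OC)cc1OC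
A4 | alternative 2 | methyl (2S,3S)-2-(2,4-dimethoxyphenyl)-4-methoxy-6-[2-(4-methoxyphenyl)ethyl]-2,3-dihydro-1-benzofuran-3-carboxylate | COc1ccc(CCc2cc(OC)c3c(c2)O[C@H](c2ccc(OC)cc2OC)[C@H]3C(=O)OC)cc1
A5 | alternative 2 | (2S)-2-(2,4-dimethoxyphenyl)-5-methoxy-7-[2-(4-methoxyphenyl)ethyl]-2,3-dihydro-4H-chromen-4-one | COc1ccc(CCc2cc(OC)c3c(c2)O[C@H](c2ccc(OC)cc2OC)CC3=O)cc1
A6 | alternative 3 | 5-{(2S,3S)-2-(2,4-dimethoxyphenyl)-4-methoxy-6-[2-(4-methoxyphenyl)ethyl]-2,3-dihydro-1-benzofuran-3-yl}-7-hydroxy-2,2-dimethyl-4H-1,3-benzodioxin-4-one | COc1ccc(CCc2cc(OC)c3c(c2)O[C@H](c2ccc(OC)cc2OC)[C@H]3c2cc(O)cc4OC(C)(C)OC(=O)c24)cc1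
A7 | alternative 3 | 6-{4-[(2S,3S)-2-(2,4-dimethoxyphenyl)-4-methoxy-6-[2-(4-methoxyphenyl)ethyl]-2,3-dihydro-1-benzofuran-3-yl]-2,4-dioxobutyl}-2,2-dimethyl-4H-1,3-dioxin-4-one | COc1ccc(CCc2cc(OC)c3c(c2)O[C@H](c2ccc(OC)cc2OC)[C@H]3C(=O)CC(=O)CC2=CC(=O)OC(C)(C)O2)cc1
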